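The stereocentre C2 in flavanone ring C is bonded to O1, H and the 4-methoxyphenyl ring B. Without the C2–C3 bond it is the OCH2 carbon of a 4-methoxybenzyl ether on C8a, five bonds from C3 (C3–C4–C4a–C8a–O1–C2), the carbon next to the C4 carbonyl.
Cuts, in order: C2–C3 of flavanone ring C (back to an aryl diazomethyl ketone), the biaryl bond from flavanone C6 to C3' of the flavone B ring, the flavone pyranone ring (back to a chalcone), and the benzylic O–C bonds. Both halves lead back to phloroacetophenone.
Flavone half, forward: bis-benzylation, Claisen–Schmidt condensation with 3-bromo-4-methoxybenzaldehyde, oxidative closure of the flavone pyranone ring, borylation.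
Flavanone half, forward: bis-4-methoxybenzylation (one ether supplies C2 and ring B, the other protects O7) and iodination. The halves are then coupled, O5 is silylated, acetyl becomes diazoacetyl, flavanone ring C closes last, and two deprotections follow.
Stereochemistry: C2 (S), the only stereocentre, is set by catalyst control in the ring C closure, where Rh2(PTTL)4 selects the pro-S hydrogen of the OCH2 group. The two later steps are buffered or neutral.

Key step: step 10

Assumption: Rh2(PTTL)4 is used as the enantiomer that delivers the (2S) product; the two enantiomers are equally accessible.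
Assumption: the C6–C3' axis (ortho groups two oxygens, one methoxy, one hydrogen) is taken to rotate freely in the target, whose structure defines no axial configuration, so any rotamers of protected intermediates converge on deprotection.

Step 1
Reactants: 1 phloroacetophenone (2',4',6'-trihydroxyacetophenone)
Product: 2 dibenzyl ether 4',6'-bis(benzyloxy)-2'-hydroxyacetophenone
Conditions: BnBr (2.1 equiv), K2CO3 (2.2 equiv), DMF, 60 °C
Reagents that add atoms: benzyl bromide (BrCc1ccccc1)
Why: Williamson ether synthesis in which two equivalents of halide alkylate the para hydroxyl and one ortho hydroxyl, after which the last phenol is locked in a hydrogen bond to the acetyl oxygen and stays free.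

Step 2
Reactants: 2 dibenzyl ether; 3 3-bromo-4-methoxybenzaldehyde
Product: 4 chalcone (E)-1-[2,4-bis(benzyloxy)-6-hydroxyphenyl]-3-(3-bromo-4-methoxyphenyl)prop-2-en-1-one
Conditions: KOH (50 % aq.), EtOH, rt
Reagents that add atoms: none
Why: Claisen–Schmidt condensation in which only the methyl ketone can enolise and only the aldehyde is a good acceptor, and loss of water under the basic conditions gives the conjugated (E)-enone.

Step 3
Reactants: 4 chalcone
Product: 5 bromoflavone 5,7-bis(benzyloxy)-2-(3-bromo-4-methoxyphenyl)-4H-chromen-4-one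
Conditions: I2 (10 mol %), DMSO, 130 °C
Reagents that add atoms: none
Why: Iodine-catalysed oxidative cyclisation of a 2'-hydroxychalcone, in which the free phenol adds to the enone and the new ring is dehydrogenated with DMSO as terminal oxidant, conditions that leave benzyl ethers and the aryl bromide untouched.

Step 4
Reactants: 5 bromoflavone
Product: 6 flavone boronate 5,7-bis(benzyloxy)-2-[4-methoxy-3-(4,4,5,5-tetramethyl-1,3,2-dioxaborolan-2-yl)phenyl]-4H-chromen-4-one
Conditions: B2pin2, PdCl2(dppf) (5 mol %), KOAc, 1,4-dioxane, 90 °C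
Reagents that add atoms: bis(pinacolato)diboron (CC1(C)OB(OC1(C)C)B1OC(C)(C)C(C)(C)O1)
Why: Miyaura borylation in which zerovalent palladium inserts into the only C–Br bond and the acetate complex transmetalates with the diboron reagent, the weak base KOAc suppressing homocoupling and sparing the pyranone.

Step 5
Reactants: 1 phloroacetophenone; 7 4-methoxybenzyl chloride
Product: 8 bis(4-methoxybenzyl) ether 2'-hydroxy-4',6'-bis(4-methoxybenzyloxy)acetophenone
Conditions: 7 (2.1 equiv), K2CO3 (2.2 equiv), DMF, rt to 50 °C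
Reagents that add atoms: none
Why: Williamson ether synthesis with the same selectivity as in step 1, which places one 4-methoxybenzyl group on the ortho oxygen that becomes O1 (its CH2 is the future C2) and one on the future O7 as a protecting group.

Step 6
Reactants: 8 bis(4-methoxybenzyl) ether
Product: 9 aryl iodide 2'-hydroxy-3'-iodo-4',6'-bis(4-methoxybenzyloxy)acetophenone
Conditions: NIS (1.05 equiv), DMF, 0 °C to rt, dark
Reagents that add atoms: N-iodosuccinimide (O=C1CCC(=O)N1I)
Why: Electrophilic aromatic iodination directed to the position ortho to the free chelated phenol (future C6), which is more nucleophilic and less crowded than the position between the two benzylic ethers, while the anisyl rings are far less activated than the phloroglucinol ring.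

Step 7
Reactants: 9 aryl iodide; 6 flavone boronate
Product: 10 biaryl hydroxy ketone 2-{3-[3-acetyl-2-hydroxy-4,6-bis(4-methoxybenzyloxy)phenyl]-4-methoxyphenyl}-5,7-bis(benzyloxy)-4H-chromen-4-one
Conditions: Pd(OAc)2 (5 mol %), SPhos (10 mol %), K3PO4, 1,4-dioxane/H2O, 90 °C
Reagents that add atoms: none
Why: Suzuki–Miyaura coupling, for which the bulky electron-rich biarylphosphine is chosen because it promotes oxidative addition to the electron-rich iodide and reductive elimination to a biaryl with three ortho substituents, free ortho phenols being tolerated.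

Step 8
Reactants: 10 biaryl hydroxy ketone
Product: 11 silyl ether 2-{3-[3-acetyl-2-(tert-butyldimethylsilyloxy)-4,6-bis(4-methoxybenzyloxy)phenyl]-4-methoxyphenyl}-5,7-bis(benzyloxy)-4H-chromen-4-one
Conditions: TBSOTf, 2,6-lutidine, CH2Cl2, 0 °C to rt
Reagents that add atoms: tert-butyldimethylsilyl trifluoromethanesulfonate (CC(C)(C)[Si](C)(C)OS(=O)(=O)C(F)(F)F)
Why: Silylation of a hindered hydrogen-bonded phenol with the highly electrophilic silyl triflate, the weak hindered base avoiding enol silylation of the ketone, to give an O5 group that has no C–H bond next to oxygen.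

Step 9
Reactants: 11 silyl ether
Product: 13 aryl diazomethyl ketone 5,7-bis(benzyloxy)-2-{3-[2-(tert-butyldimethylsilyloxy)-3-(diazoacetyl)-4,6-bis(4-methoxybenzyloxy)phenyl]-4-methoxyphenyl}-4H-chromen-4-one, via trifluoroacetyl diketone 12 (not isolated)
Conditions: LiHMDS, THF, −78 °C, then CF3CO2CH2CF3; cold dilute HCl work-up; crude 12, p-ABSA, Et3N, H2O (1 equiv), MeCN/CH2Cl2, rt
Reagents that add atoms: 2,2,2-trifluoroethyl trifluoroacetate (O=C(OCC(F)(F)F)C(F)(F)F; adds CF3CO in 12); 4-acetamidobenzenesulfonyl azide (CC(=O)Nc1ccc(cc1)S(=O)(=O)N=[N+]=[N-]; adds N2 in 13)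
Why: Detrifluoroacetylative variant of the Regitz diazo transfer, in which the methyl ketone is deprotonated and C-trifluoroacetylated to activate the alpha carbon and the sulfonyl azide then delivers N2 while the trifluoroacetyl group leaves on the sulfonamide nitrogen, a sequence suited to methyl ketones that resist direct diazo transfer.

Step 10
Reactants: 13 aryl diazomethyl ketone
Product: 14 protected flavanone (2S)-6-{5-[5,7-bis(benzyloxy)-4-oxo-4H-chromen-2-yl]-2-methoxyphenyl}-5-(tert-butyldimethylsilyloxy)-7-(4-methoxybenzyloxy)-2-(4-methoxyphenyl)chroman-4-one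
Conditions: Rh2(PTTL)4 (2 mol %, the enantiomer that delivers the drawn configuration), 4 Å molecular sieves, CH2Cl2, 0 °C, 13 added over 4 h by syringe pump (final 0.005 M)
Reagents that add atoms: none
Why: Rh2(PTTL)4, a paddlewheel dimer of divalent rhodium carrying four N-phthaloyl-tert-leucinate ligands, displaces N2 from 13 to give an electrophilic carbenoid at the future C3, which takes up one benzylic C–H bond of the neighbouring OCH2Ar group in a concerted, asynchronous three-centre transition state with hydride-transfer character and retention at carbon. The closest known reaction type is the enantioselective intramolecular C–H insertion of 2-alkoxyaryl alpha-diazo ketones to 2-substituted chroman-4-ones under chiral dirhodium tetracarboxylates. Ring C (O1–C2–C3–C4–C4a–C8a) closes by 1,6-insertion through formation of C2–C3, the only ring size open to insertion because the fifth atom from the carbenoid is oxygen and the silyl methyl groups on the other side would demand a seven-membered transition state. C2 is controlled by the catalyst alone, since the phthalimido walls around the rhodium face of the chosen enantiomer should let only the pro-S hydrogen approach the carbenoid, and its replacement with retention gives (2S). The selectivity needed is insertion over capture of the carbenoid by the ether oxygen (five-membered oxonium ylide, then Stevens [1,2]-shift of the benzyl group); it should be secured by the double activation of the C–H bond (alpha to oxygen, benzylic to an anisyl ring), by the low basicity of an aryl ether oxygen conjugated to the acylated ring A, by the two ortho substituents that twist the carbonyl out of the plane a benzofuranone-type ylide requires, and by the use of a rhodium carboxylate rather than copper at low temperature. Slow addition at high dilution suppresses carbene dimerisation and intermolecular attack on the remote benzylic ethers, and the neutral medium leaves the new stereocentre untouched.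

Step 11
Reactants: 14 protected flavanone
Product: 15 chelated phenol (2S)-6-{5-[5,7-bis(benzyloxy)-4-oxo-4H-chromen-2-yl]-2-methoxyphenyl}-5-hydroxy-7-(4-methoxybenzyloxy)-2-(4-methoxyphenyl)chroman-4-one
Conditions: TBAF/AcOH (1:1), THF, 0 °C
Reagents that add atoms: none
Why: Fluoride-induced cleavage of an aryl silyl ether, buffered with acetic acid so that the liberated phenoxide is protonated at once and no base is present that could open ring C by beta-elimination and racemise C2.

Step 12
Reactants: 15 chelated phenol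
Product: 16 target (2S)-6-[5-(5,7-dihydroxy-4-oxo-4H-chromen-2-yl)-2-methoxyphenyl]-5,7-dihydroxy-2-(4-methoxyphenyl)chroman-4-one
Conditions: H2 (1 atm), Pd/C (10 %), THF/EtOAc, rt
Reagents that add atoms: none
Why: Catalytic hydrogenolysis under neutral conditions of the three primary benzylic aryl ethers, which should react faster than the cyclic secondary C2–O1 bond or the flavone double bond, so that C2 keeps its configuration if the reaction is stopped after uptake of three equivalents of hydrogen.

Compound list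
1 | 2',4',6'-trihydroxyacetophenone | CC(=O)c1c(O)cc(O)cc1O | starting material
2 | 4',6'-bis(benzyloxy)-2'-hydroxyacetophenone | CC(=O)c1c(O)cc(OCc2ccccc2)cc1OCc1ccccc1 | intermediate
3 | 3-bromo-4-methoxybenzaldehyde | COc1ccc(C=O)cc1Br | starting material
4 | (E)-1-[2,4-bis(benzyloxy)-6-hydroxyphenyl]-3-(3-bromo-4-methoxyphenyl)prop-2-en-1-one | O=C(/C=C/c1ccc(OC)c(Br)c1)c1c(O)cc(OCc2ccccc2)cc1OCc1ccccc1 | intermediate
5 | 5,7-bis(benzyloxy)-2-(3-bromo-4-methoxyphenyl)-4H-chromen-4-one | COc1ccc(-c2cc(=O)c3c(OCc4ccccc4)cc(OCc4ccccc4)cc3o2)cc1Br | intermediate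
6 | 5,7-bis(benzyloxy)-2-[4-methoxy-3-(4,4,5,5-tetramethyl-1,3,2-dioxaborolan-2-yl)phenyl]-4H-chromen-4-one | COc1ccc(-c2cc(=O)c3c(OCc4ccccc4)cc(OCc4ccccc4)cc3o2)cc1B1OC(C)(C)C(C)(C)O1 | intermediate
7 | 4-methoxybenzyl chloride | COc1ccc(CCl)cc1 | starting material
8 | 2'-hydroxy-4',6'-bis(4-methoxybenzyloxy)acetophenone | CC(=O)c1c(O)cc(OCc2ccc(OC)cc2)cc1OCc1ccc(OC)cc1 | intermediate
9 | 2'-hydroxy-3'-iodo-4',6'-bis(4-methoxybenzyloxy)acetophenone | CC(=O)c1c(O)c(I)c(OCc2ccc(OC)cc2)cc1OCc1ccc(OC)cc1 | intermediate
10 | 2-{3-[3-acetyl-2-hydroxy-4,6-bis(4-methoxybenzyloxy)phenyl]-4-methoxyphenyl}-5,7-bis(benzyloxy)-4H-chromen-4-one | CC(=O)c1c(O)c(-c2cc(-c3cc(=O)c4c(OCc5ccccc5)cc(OCc5ccccc5)cc4o3)ccc2OC)c(OCc2ccc(OC)cc2)cc1OCc1ccc(OC)cc1 | intermediate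
11 | 2-{3-[3-acetyl-2-(tert-butyldimethylsilyloxy)-4,6-bis(4-methoxybenzyloxy)phenyl]-4-methoxyphenyl}-5,7-bis(benzyloxy)-4H-chromen-4-one | CC(=O)c1c(O[Si](C)(C)C(C)(C)C)c(-c2cc(-c3cc(=O)c4c(OCc5ccccc5)cc(OCc5ccccc5)cc4o3)ccc2OC)c(OCc2ccc(OC)cc2)cc1OCc1ccc(OC)cc1 | intermediate
12 | 5,7-bis(benzyloxy)-2-{3-[2-(tert-butyldimethylsilyloxy)-4,6-bis(4-methoxybenzyloxy)-3-(4,4,4-trifluoro-3-oxobutanoyl)phenyl]-4-methoxyphenyl}-4H-chromen-4-one | FC(F)(F)C(=O)CC(=O)c1c(O[Si](C)(C)C(C)(C)C)c(-c2cc(-c3cc(=O)c4c(OCc5ccccc5)cc(OCc5ccccc5)cc4o3)ccc2OC)c(OCc2ccc(OC)cc2)cc1OCc1ccc(OC)cc1 | intermediate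
13 | 5,7-bis(benzyloxy)-2-{3-[2-(tert-butyldimethylsilyloxy)-3-(diazoacetyl)-4,6-bis(4-methoxybenzyloxy)phenyl]-4-methoxyphenyl}-4H-chromen-4-one | [N-]=[N+]=CC(=O)c1c(O[Si](C)(C)C(C)(C)C)c(-c2cc(-c3cc(=O)c4c(OCc5ccccc5)cc(OCc5ccccc5)cc4o3)ccc2OC)c(OCc2ccc(OC)cc2)cc1OCc1ccc(OC)cc1 | intermediate
14 | (2S)-6-{5-[5,7-bis(benzyloxy)-4-oxo-4H-chromen-2-yl]-2-methoxyphenyl}-5-(tert-butyldimethylsilyloxy)-7-(4-methoxybenzyloxy)-2-(4-methoxyphenyl)chroman-4-one | COc1ccc([C@@H]2CC(=O)c3c(cc(OCc4ccc(OC)cc4)c(-c4cc(-c5cc(=O)c6c(OCc7ccccc7)cc(OCc7ccccc7)cc6o5)ccc4OC)c3O[Si](C)(C)C(C)(C)C)O2)cc1 | intermediate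
15 | (2S)-6-{5-[5,7-bis(benzyloxy)-4-oxo-4H-chromen-2-yl]-2-methoxyphenyl}-5-hydroxy-7-(4-methoxybenzyloxy)-2-(4-methoxyphenyl)chroman-4-one | COc1ccc([C@@H]2CC(=O)c3c(cc(OCc4ccc(OC)cc4)c(-c4cc(-c5cc(=O)c6c(OCc7ccccc7)cc(OCc7ccccc7)cc6o5)ccc4OC)c3O)O2)cc1 | intermediate
16 | (2S)-6-[5-(5,7-dihydroxy-4-oxo-4H-chromen-2-yl)-2-methoxyphenyl]-5,7-dihydroxy-2-(4-methoxyphenyl)chroman-4-one | COc1ccc([C@@H]2CC(=O)c3c(cc(O)c(-c4cc(-c5cc(=O)c6c(O)cc(O)cc6o5)ccc4OC)c3O)O2)cc1 | target

Total step count: 12.
Longest linear sequence: 10 steps (steps 1, 2, 3, 4, 7, 8, 9, 10, 11, 12).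

Steps most likely to fail

Step 10. The carbenoid may be captured by the ether oxygen, followed by [1,2]-shift of the benzyl group, or the catalyst may discriminate poorly between the two enantiotopic hydrogens.
- The fallback sets out from 11, returns at 14, and forms the C2–aryl bond instead of C2–C3.
- DDQ in wet CH2Cl2 removes both 4-methoxybenzyl ethers of 11, benzyl and silyl ethers staying, to give the dihydroxy ketone F1.
- A Mitsunobu reaction with 4-methoxybenzyl alcohol (PPh3, DIAD, THF) re-alkylates only the hydroxyl para to the acetyl group, not the chelated ortho one, and gives the ortho-hydroxy ketone F2.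
- DMF dimethyl acetal in warm toluene converts the acetyl group into the enaminone F3. On brief treatment with acid this closes with loss of dimethylamine to the chromone F4.
- Asymmetric conjugate addition of 4-methoxyphenylboronic acid to F4 then gives 14. Conditions are Pd(OCOCF3)2, the t-BuPyOx enantiomer that leads to (2S), NH4PF6, H2O, ClCH2CH2Cl, 60 °C.

Step 9. The silyl group may migrate from the phenol oxygen to the neighbouring enolate oxygen during deprotonation, or the silyl ether may be lost in the wet amine medium of the diazo transfer.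
- The fallback sets out from 11, returns at 13, and forms no enolate.
- Riley oxidation with SeO2 in wet 1,4-dioxane turns the acetyl methyl group into the aldehyde of the aryl glyoxal F5.
- Tosylhydrazide condenses at the aldehyde carbon to give the monotosylhydrazone F6.
- Et3N in CH2Cl2 eliminates toluenesulfinate in a Bamford–Stevens-type reaction to give 13.

Step 7. Transmetalation and reductive elimination may be slow at a site that ends with three ortho substituents, so that protodeboronation of the boronate and hydrodeiodination of the iodide overtake coupling.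
- The fallback sets out from 5, returns at 10, and replaces boron by tin, so that transmetalation needs no aqueous base and runs through an aryl copper species.
- Stannylation of 5 with hexamethylditin and Pd(PPh3)4 in toluene gives the aryl stannane F7.
- Stille coupling of F7 with 9 (Pd(PPh3)4, CuI, CsF, DMF) gives 10.

Further compounds
F1 | step 10 | 2-{3-[3-acetyl-2-(tert-butyldimethylsilyloxy)-4,6-dihydroxyphenyl]-4-methoxyphenyl}-5,7-bis(benzyloxy)-4H-chromen-4-one | CC(=O)c1c(O[Si](C)(C)C(C)(C)C)c(-c2cc(-c3cc(=O)c4c(OCc5ccccc5)cc(OCc5ccccc5)cc4o3)ccc2OC)c(O)cc1O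
F2 | step 10 | 2-{3-[3-acetyl-2-(tert-butyldimethylsilyloxy)-4-hydroxy-6-(4-methoxybenzyloxy)phenyl]-4-methoxyphenyl}-5,7-bis(benzyloxy)-4H-chromen-4-one | CC(=O)c1c(O[Si](C)(C)C(C)(C)C)c(-c2cc(-c3cc(=O)c4c(OCc5ccccc5)cc(OCc5ccccc5)cc4o3)ccc2OC)c(OCc2ccc(OC)cc2)cc1O
F3 | step 10 | 5,7-bis(benzyloxy)-2-{3-[2-(tert-butyldimethylsilyloxy)-3-[(E)-3-(dimethylamino)acryloyl]-4-hydroxy-6-(4-methoxybenzyloxy)phenyl]-4-methoxyphenyl}-4H-chromen-4-one | CN(C)/C=C/C(=O)c1c(O[Si](C)(C)C(C)(C)C)c(-c2cc(-c3cc(=O)c4c(OCc5ccccc5)cc(OCc5ccccc5)cc4o3)ccc2OC)c(OCc2ccc(OC)cc2)cc1O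
F4 | step 10 | 6-{5-[5,7-bis(benzyloxy)-4-oxo-4H-chromen-2-yl]-2-methoxyphenyl}-5-(tert-butyldimethylsilyloxy)-7-(4-methoxybenzyloxy)-4H-chromen-4-one | O=c1ccoc2cc(OCc3ccc(OC)cc3)c(-c3cc(-c4cc(=O)c5c(OCc6ccccc6)cc(OCc6ccccc6)cc5o4)ccc3OC)c(O[Si](C)(C)C(C)(C)C)c12
F5 | step 9 | 2-{3-[5,7-bis(benzyloxy)-4-oxo-4H-chromen-2-yl... aryl]} glyoxal: 2-oxo-2-{3-{5-[5,7-bis(benzyloxy)-4-oxo-4H-chromen-2-yl]-2-methoxyphenyl}-2-(tert-butyldimethylsilyloxy)-4,6-bis(4-methoxybenzyloxy)phenyl}acetaldehyde | O=CC(=O)c1c(O[Si](C)(C)C(C)(C)C)c(-c2cc(-c3cc(=O)c4c(OCc5ccccc5)cc(OCc5ccccc5)cc4o3)ccc2OC)c(OCc2ccc(OC)cc2)cc1OCc1ccc(OC)cc1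
F6 | step 9 | (E)-4-toluenesulfonylhydrazone at the aldehyde carbon of F5 | Cc1ccc(cc1)S(=O)(=O)N/N=C/C(=O)c1c(O[Si](C)(C)C(C)(C)C)c(-c2cc(-c3cc(=O)c4c(OCc5ccccc5)cc(OCc5ccccc5)cc4o3)ccc2OC)c(OCc2ccc(OC)cc2)cc1OCc1ccc(OC)cc1
F7 | step 7 | 5,7-bis(benzyloxy)-2-[4-methoxy-3-(trimethylstannyl)phenyl]-4H-chromen-4-one | COc1ccc(-c2cc(=O)c3c(OCc4ccccc4)cc(OCc4ccccc4)cc3o2)cc1[Sn](C)(C)C
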